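For the late hours of this flask we want to know how much Q still stands, so we start from the readings of Q.

| flask | Q | remark | time |
|---|---|---|---|
| Sunday's | 0.050 M | the very flask that is asked about, followed so far |  |
| Saturday's | 0.034 M | run made earlier |  |
| flask | 0.050 M |  | 10 h |

| run | time / h | D / % | Q / % |
|---|---|---|---|
| Sunday's | 0.417 | 1.3 | 91.5 |
| Sunday's | 1.00 | 5.0 | 80.7 |
| Sunday's | 2.00 | 16.6 | 64.7 |
| Sunday's | 5.00 | 44.8 | 33.9 |
| Saturday's | 0.500 | 1.1 | 90.2 |
| Saturday's | 1.33 | 9.3 | 74.5 |
| Saturday's | 3.00 | 26.5 | 52.0 |
| Saturday's | 8.00 | 63.0 | 16.2 |

(standard deviation of a reading: 0.5 percentage points)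

- the numbers in the tables scatter by 0.5 percentage points (one standard deviation)
- the reaction counts as stopped when no species that holds the Q changes by six tenths of a point or more over the second half of the time

- the state of affairs at 10 h: stopped, and by what, or still going (it is still moving / all of Q has reacted / forward and back rates have come level)
- the D standing at 10 h, as a percentage of the Q charged

Saturday's reading of 52.0 % at 3.00 h gives 3.18 h as the time in which whatever Q is present falls to half, our Q half-life, the mark of a first-order decay. But that run was charged at 0.034 M, so we try the half-life on Sunday's charge of 0.050 M: it leaves 33.6 % of the charge at 5.00 h, against a reading of 33.9 % with a scatter of 0.5 percentage points. Carried to 10 h, it leaves 11.3 % in this flask. So by our reckoning Q falls 22 points over the second half of the time, and by the rule for stopping given above this flask is still moving at 10 h.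

The forecast, which holds that “Q falls first-order in both runs”, says it is still moving, with D at 70 %.

In the flask it is still moving, with D at 70.5 %.

    G ⇌ L (K = 0.460, k = 0.00660 h⁻¹)
    E → D (k = 0.790 h⁻¹)
    Q → E (k = 0.182 h⁻¹)
    Q → G (k = 0.0360 h⁻¹)

In this flask Q fed E and G, the path to E using Q 5.1 times as fast as the path to G at the start, while E passed on to D, and at 10 h there stood Q 11.3 %, E 3.58 %, G 14.0 %. A reading of this flask taken at 8.50 h would have put D 5 points lower. The Q half-life carried to 25 h leaves 0.430 %, and the flask left that long holds D at 83.0 % and Q at 0.430 %.

The data were generated by integration for substances that don't exist.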